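**Plan**
- Retrosynthesis: the four methoxymethyl (MOM) ethers are removed first; then the C2–C1' bond between the pyranone ring and the resorcinol ring is cut; then the C6–CH2 bond of the lavandulyl side chain; last, inside the side chain, the bond between the stereocentre and the prenyl CH2, and the acyl–N bond to a chiral auxiliary.
- Forward: the A/C bicycle is bought intact as 5,7-dihydroxychromone and differentiated (7-O-MOM, iodination at C6 ortho to the free 5-OH, 5-O-MOM). The side chain is joined at C6 by an sp3–sp2 Negishi coupling, the B ring is joined last at C2, and acetal cleavage ends the route.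
- Enabling feature: the C2–H of the 4H-pyran-4-one ring is a vinylic C–H bonded to ring oxygen O1 and β to C4=O, the most acidic C–H of the chromone. The unfunctionalised chromone can therefore be metalated there and arylated in one operation, with no activating group to install or remove.
- Stereochemistry: the single stereocentre comes from an Evans deconjugative alkylation controlled by (R)-4-benzyl-2-oxazolidinone and is carried through unchanged. Its descriptor changes from R to S at the aryl coupling only through CIP ranking.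

Key step: step 10

Remark: 5,7-dihydroxychromone, 4-bromoresorcinol and TMPZnCl·LiCl (2,2,6,6-tetramethylpiperidinylzinc chloride–lithium chloride, THF solution) are taken as purchasable.

**Route**

Step 1
Reactants: 1 (4R)-4-benzyl-1,3-oxazolidin-2-one; 2 3-methylbut-2-enoyl chloride
Product: 4 (4R)-4-benzyl-3-(3-methylbut-2-enoyl)-1,3-oxazolidin-2-one, via lithium oxazolidinide 3 (not isolated)
Conditions: n-BuLi, THF, −78 °C; then 2, −78 → 0 °C
Reagents that add atoms: none
Why: N-acylation of the lithiated Evans auxiliary by the acid chloride, in which the nitrogen anion should be acylated at −78 °C faster than it deprotonates the γ-methyl group of 2.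

Step 2
Reactants: 4 (4R)-4-benzyl-3-(3-methylbut-2-enoyl)-1,3-oxazolidin-2-one; 5 1-bromo-3-methylbut-2-ene (prenyl bromide)
Product: 7 (4R)-4-benzyl-3-[(2R)-5-methyl-2-(prop-1-en-2-yl)hex-4-enoyl]-1,3-oxazolidin-2-one, via sodium Z-dienolate 6 (not isolated)
Conditions: NaHMDS, THF, −78 °C; then 5, −78 → −45 °C; cold quench with AcOH
Reagents that add atoms: none
Why: Evans asymmetric deconjugative α-alkylation, in which γ-deprotonation gives the sodium-chelated Z-dienolate that should react at Cα on the face opposite the C4 benzyl group, setting the (2R) centre and moving the double bond into the isopropenyl position.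

Step 3
Reactants: 7 (4R)-4-benzyl-3-[(2R)-5-methyl-2-(prop-1-en-2-yl)hex-4-enoyl]-1,3-oxazolidin-2-one
Product: 8 (2R)-5-methyl-2-(prop-1-en-2-yl)hex-4-en-1-ol [(R)-lavandulol]
Conditions: LiBH4, H2O (1 equiv), Et2O, 0 °C
Reagents that add atoms: none
Why: reductive cleavage of the N-acyloxazolidinone by LiBH4 should give the primary alcohol and release the auxiliary without base-mediated epimerisation of the α-centre or reduction of the two alkenes.

Step 4
Reactants: 8 (R)-lavandulol
Product: 9 (2R)-1-iodo-5-methyl-2-(prop-1-en-2-yl)hex-4-ene [(R)-lavandulyl iodide]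
Conditions: I2, PPh3, imidazole, CH2Cl2, 0 °C → rt
Reagents that add atoms: iodine, II
Why: Appel-type iodination, in which iodide displaces the alkoxyphosphonium group by SN2 at the CH2 carbon, so the adjacent stereocentre is not involved.

Step 5
Reactants: 10 5,7-dihydroxy-4H-chromen-4-one
Product: 11 5-hydroxy-7-(methoxymethoxy)-4H-chromen-4-one
Conditions: MOMCl (1.1 equiv), i-Pr2NEt, CH2Cl2–DMF, 0 °C → rt
Reagents that add atoms: chloromethyl methyl ether (MOMCl), COCCl
Why: selective O-alkylation (Williamson-type acetal formation) of the more acidic, non-chelated 7-OH, while the 5-OH stays free because it is hydrogen-bonded to C4=O.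

Step 6
Reactants: 11 5-hydroxy-7-(methoxymethoxy)-4H-chromen-4-one
Product: 12 5-hydroxy-6-iodo-7-(methoxymethoxy)-4H-chromen-4-one
Conditions: BnNMe3·ICl2 (1.05 equiv), CaCO3, CH2Cl2–MeOH, rt
Reagents that add atoms: benzyltrimethylammonium dichloroiodate, C[N+](C)(C)Cc1ccccc1.Cl[I-]Cl
Why: electrophilic aromatic iodination, which on 5-hydroxy-7-alkoxy chromones and flavones should go to C6 (ortho to the free chelated phenol) and not to C8, with CaCO3 buffering the HCl so the MOM ether survives.

Step 7
Reactants: 12 5-hydroxy-6-iodo-7-(methoxymethoxy)-4H-chromen-4-one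
Product: 14 6-iodo-5,7-bis(methoxymethoxy)-4H-chromen-4-one, via sodium 5-phenoxide 13 (not isolated)
Conditions: NaH, DMF, 0 °C; then MOMCl, 0 °C → rt
Reagents that add atoms: chloromethyl methyl ether (MOMCl), COCCl
Why: Williamson O-alkylation, in which irreversible deprotonation by NaH breaks the chelate of the 5-OH and the phenoxide is then alkylated by MOMCl.

Step 8
Reactants: 9 (R)-lavandulyl iodide; 14 6-iodo-5,7-bis(methoxymethoxy)-4H-chromen-4-one
Product: 16 5,7-bis(methoxymethoxy)-6-[(2S)-5-methyl-2-(prop-1-en-2-yl)hex-4-en-1-yl]-4H-chromen-4-one, via (R)-lavandulylzinc iodide 15 (not isolated)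
Conditions: 9 (1.5 equiv), Zn dust (activated), LiCl, THF, 40 °C; then 14, Pd(OAc)2 (5 mol %), SPhos (10 mol %), THF–NMP, 50 °C
Reagents that add atoms: none
Why: Negishi sp3–sp2 cross-coupling, in which zinc insertion into the primary C–I bond leaves the β-stereocentre untouched and a bulky biarylphosphine palladium catalyst should couple the alkylzinc with the di-ortho-alkoxy aryl iodide faster than β-hydride elimination, the chromone carbonyl being inert to RZnI.

Step 9
Reactants: 17 4-bromobenzene-1,3-diol
Product: 18 1-bromo-2,4-bis(methoxymethoxy)benzene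
Conditions: MOMCl (2.5 equiv), i-Pr2NEt, CH2Cl2, 0 °C → rt
Reagents that add atoms: chloromethyl methyl ether (MOMCl), COCCl
Why: twofold O-alkylation of the phenols to MOM acetals, which tolerate organozinc reagents and palladium catalysis.

Step 10
Reactants: 16 5,7-bis(methoxymethoxy)-6-[(2S)-5-methyl-2-(prop-1-en-2-yl)hex-4-en-1-yl]-4H-chromen-4-one; 18 1-bromo-2,4-bis(methoxymethoxy)benzene
Product: 20 2-[2,4-bis(methoxymethoxy)phenyl]-5,7-bis(methoxymethoxy)-6-[(2S)-5-methyl-2-(prop-1-en-2-yl)hex-4-en-1-yl]-4H-chromen-4-one, via 2-chromonylzinc chloride 19 (not isolated)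
Conditions: TMPZnCl·LiCl (1.3 equiv), THF, 25 °C; then 18 (1.3 equiv), Pd(OAc)2 (4 mol %), SPhos (8 mol %), 50 °C
Reagents that add atoms: none
Why: The hindered zinc amide removes the C2–H of the pyranone ring, the most acidic C–H of 16 because the sp2 carbanion sits on the carbon bonded to ring oxygen O1 and β to C4=O, and gives the covalent 2-chromonylzinc chloride 19, which should neither open the ring nor add to C4=O. Pd(0)/SPhos then undergoes oxidative addition into the C–Br bond of 18, transmetalation with 19 and reductive elimination, forming the C2–C1' bond. The closest known reaction type is the TMP-zinc base metalation of chromones at C2 followed by Negishi arylation to flavones. No ring is closed and no stereocentre is created; the (S) centre of the side chain carries no acidic hydrogen and is not touched. The step needs site selectivity for C2 over C3, C8 and the allylic and benzylic positions, which the O1-induced acidity and the absence of magnesium or boron Lewis acids on C4=O should secure. It also needs chemoselectivity toward the two alkenes and four acetals, which organozinc and Pd(0) chemistry tolerate.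

Step 11
Reactants: 20 2-[2,4-bis(methoxymethoxy)phenyl]-5,7-bis(methoxymethoxy)-6-[(2S)-5-methyl-2-(prop-1-en-2-yl)hex-4-en-1-yl]-4H-chromen-4-one
Product: 21 2-(2,4-dihydroxyphenyl)-5,7-dihydroxy-6-[(2S)-5-methyl-2-(prop-1-en-2-yl)hex-4-en-1-yl]-4H-chromen-4-one (target)
Conditions: 3 M aq. HCl, MeOH, 40 °C, monitored and stopped at full acetal cleavage
Reagents that add atoms: none
Why: acid-catalysed transacetalisation (methanolysis) of the four aryl MOM ethers, which under dilute acid should be faster than protonation of the trisubstituted and 1,1-disubstituted alkenes, as in the deprotection of prenylated flavonoids.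

**Compound list**
1 | (4R)-4-benzyl-1,3-oxazolidin-2-one | O=C1N[C@H](Cc2ccccc2)CO1 | starting material
2 | 3-methylbut-2-enoyl chloride | CC(C)=CC(=O)Cl | starting material
3 | lithium (4R)-4-benzyl-2-oxo-1,3-oxazolidin-3-ide | [Li+].O=C1[N-][C@H](Cc2ccccc2)CO1 | intermediate
4 | (4R)-4-benzyl-3-(3-methylbut-2-enoyl)-1,3-oxazolidin-2-one | CC(C)=CC(=O)N1[C@H](Cc2ccccc2)COC1=O | intermediate
5 | 1-bromo-3-methylbut-2-ene (prenyl bromide) | CC(C)=CCBr | starting material
6 | sodium Z-dienolate of 4 | C=C(C)/C=C(\[O-])N1[C@H](Cc2ccccc2)COC1=O.[Na+] | intermediate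
7 | (4R)-4-benzyl-3-[(2R)-5-methyl-2-(prop-1-en-2-yl)hex-4-enoyl]-1,3-oxazolidin-2-one | C=C(C)[C@@H](CC=C(C)C)C(=O)N1[C@H](Cc2ccccc2)COC1=O | intermediate
8 | (2R)-5-methyl-2-(prop-1-en-2-yl)hex-4-en-1-ol, (R)-lavandulol | C=C(C)[C@@H](CC=C(C)C)CO | intermediate
9 | (2R)-1-iodo-5-methyl-2-(prop-1-en-2-yl)hex-4-ene, (R)-lavandulyl iodide | C=C(C)[C@@H](CC=C(C)C)CI | intermediate
10 | 5,7-dihydroxy-4H-chromen-4-one | O=c1ccoc2cc(O)cc(O)c12 | starting material
11 | 5-hydroxy-7-(methoxymethoxy)-4H-chromen-4-one | COCOc1cc(O)c2c(c1)occc2=O | intermediate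
12 | 5-hydroxy-6-iodo-7-(methoxymethoxy)-4H-chromen-4-one | COCOc1cc2occc(=O)c2c(O)c1I | intermediate
13 | sodium 6-iodo-7-(methoxymethoxy)-4-oxo-4H-chromen-5-olate | COCOc1cc2occc(=O)c2c([O-])c1I.[Na+] | intermediate
14 | 6-iodo-5,7-bis(methoxymethoxy)-4H-chromen-4-one | COCOc1cc2occc(=O)c2c(OCOC)c1I | intermediate
15 | [(2R)-5-methyl-2-(prop-1-en-2-yl)hex-4-en-1-yl]zinc iodide | C=C(C)[C@@H](CC=C(C)C)C[Zn]I | intermediate
16 | 5,7-bis(methoxymethoxy)-6-[(2S)-5-methyl-2-(prop-1-en-2-yl)hex-4-en-1-yl]-4H-chromen-4-one | C=C(C)[C@@H](CC=C(C)C)Cc1c(OCOC)cc2occc(=O)c2c1OCOC | intermediate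
17 | 4-bromobenzene-1,3-diol (4-bromoresorcinol) | Oc1ccc(Br)c(O)c1 | starting material
18 | 1-bromo-2,4-bis(methoxymethoxy)benzene | COCOc1ccc(Br)c(OCOC)c1 | intermediate
19 | {5,7-bis(methoxymethoxy)-6-[(2S)-5-methyl-2-(prop-1-en-2-yl)hex-4-en-1-yl]-4-oxo-4H-chromen-2-yl}zinc chloride | C=C(C)[C@@H](CC=C(C)C)Cc1c(OCOC)cc2oc([Zn]Cl)cc(=O)c2c1OCOC | intermediate
20 | 2-[2,4-bis(methoxymethoxy)phenyl]-5,7-bis(methoxymethoxy)-6-[(2S)-5-methyl-2-(prop-1-en-2-yl)hex-4-en-1-yl]-4H-chromen-4-one | C=C(C)[C@@H](CC=C(C)C)Cc1c(OCOC)cc2oc(-c3ccc(OCOC)cc3OCOC)cc(=O)c2c1OCOC | intermediate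
21 | 2-(2,4-dihydroxyphenyl)-5,7-dihydroxy-6-[(2S)-5-methyl-2-(prop-1-en-2-yl)hex-4-en-1-yl]-4H-chromen-4-one | C=C(C)[C@@H](CC=C(C)C)Cc1c(O)cc2oc(-c3ccc(O)cc3O)cc(=O)c2c1O | target

**Step count and risks**

Total step count: 11. Longest linear sequence: 7 steps (steps 1, 2, 3, 4, 8, 10, 11).

Steps most likely to fail:

Step 10. The metalation may go to C3 instead of C2 if lithium ion chelated between C4=O and the 5-OMOM oxygen acts as a carbonyl-bound Lewis acid. Slow coupling of the ortho-alkoxy aryl bromide may also let the zinc species be protonated or homocoupled. The fallback sets out from 16 and 18 and replaces deprotonative cross-coupling by conjugate addition and dehydrogenation. Bromine–lithium exchange on 18 (n-BuLi, THF, −78 °C), borylation with B(OiPr)3 and mild acidic work-up should give [2,4-bis(methoxymethoxy)phenyl]boronic acid F2. Palladium(II)-catalysed conjugate addition of F2 to the C2=C3 bond of 16 (Pd(OCOCF3)2, 2,2'-bipyridine, NH4PF6, H2O, ClCH2CH2Cl, 60 °C) should give the flavanone 2-[2,4-bis(methoxymethoxy)phenyl]-5,7-bis(methoxymethoxy)-6-[(2S)-5-methyl-2-(prop-1-en-2-yl)hex-4-en-1-yl]-2,3-dihydro-4H-chromen-4-one F3 as a mixture of C2 epimers, which is of no consequence. Dehydrogenation of F3 with DDQ in 1,4-dioxane at 90 °C should then return to the route at 20.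

Step 8. Transmetalation and reductive elimination at the aryl–palladium centre flanked by two MOM ethers may be slow, so that β-hydride elimination of the alkyl–palladium species (diene formation) and protodeiodination take over. Zinc insertion into 9 may also be incomplete. The fallback sets out from 9 and 14 and changes the nucleophile and the way it is made, to a B-alkyl Suzuki–Miyaura coupling. Iodine–lithium exchange on 9 (t-BuLi, Et2O, −78 °C) and trapping with B-methoxy-9-BBN should give the lithium B-lavandulyl-B-methoxy-9-borabicyclo[3.3.1]nonane ate complex F1. F1 is coupled with 14 (PdCl2(dppf), aq. K3PO4, DMF–THF, rt → 50 °C) and should return to the route at 16.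

Step 11. The protonated isopropenyl group may be captured by the neighbouring 5-OH or 7-OH (chroman formation), or the alkenes may migrate or add methanol, in competition with acetal cleavage. The fallback sets out from 20 and avoids Brønsted acid. Aprotic acetal-to-silyl-ether exchange with TMSOTf and 2,2'-bipyridyl (CH2Cl2, 0 °C → rt) should give the tetrakis(trimethylsilyl) ether 2-[2,4-bis(trimethylsilyloxy)phenyl]-5,7-bis(trimethylsilyloxy)-6-[(2S)-5-methyl-2-(prop-1-en-2-yl)hex-4-en-1-yl]-4H-chromen-4-one F4. Neutral methanolysis of F4 (MeOH, catalytic K2CO3, 0 °C) should then return to the route at 21.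

**Further compounds**
F1 | step 8 | lithium B-[(2R)-5-methyl-2-(prop-1-en-2-yl)hex-4-en-1-yl]-B-methoxy-9-borabicyclo[3.3.1]nonan-9-uide | C=C(C)[C@@H](CC=C(C)C)C[B-]1(OC)C2CCCC1CCC2.[Li+]
F2 | step 10 | [2,4-bis(methoxymethoxy)phenyl]boronic acid | COCOc1ccc(B(O)O)c(OCOC)c1
F3 | step 10 | 2-[2,4-bis(methoxymethoxy)phenyl]-5,7-bis(methoxymethoxy)-6-[(2S)-5-methyl-2-(prop-1-en-2-yl)hex-4-en-1-yl]-2,3-dihydro-4H-chromen-4-one (C2 epimers) | C=C(C)[C@@H](CC=C(C)C)Cc1c(OCOC)cc2c(c1OCOC)C(=O)CC(c1ccc(OCOC)cc1OCOC)O2
F4 | step 11 | 2-[2,4-bis(trimethylsilyloxy)phenyl]-5,7-bis(trimethylsilyloxy)-6-[(2S)-5-methyl-2-(prop-1-en-2-yl)hex-4-en-1-yl]-4H-chromen-4-one | C=C(C)[C@@H](CC=C(C)C)Cc1c(O[Si](C)(C)C)cc2oc(-c3ccc(O[Si](C)(C)C)cc3O[Si](C)(C)C)cc(=O)c2c1O[Si](C)(C)C
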